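## The problem

The target 19 is a 2',8''-linked biflavone. Flavone 1 (rings A, C, B) carries 5-OH, 7-OMe and 4'-OMe; flavone 2 (rings D, E, F) is an apigenin unit with 5-, 7- and 4'-OH. A single biaryl bond joins C2' of ring B to C8 of ring D. That bond has three ortho substituents (C1' with the pyranone on one side, O1 and the 7-oxygen of ring D on the other), so it is the hardest bond to make and is best formed before either heterocycle exists. There is no stereocentre, and the axis is specified without configuration, so nothing has to be controlled or relayed. The real selectivity problem is regiochemical: ring D is a phloroglucinol ring, and the oxygen chosen as O1 of ring E decides between the 8- and the 6-linked series. Two aryl methyl ethers must survive beside four free phenols, the 4-pyranone rings do not tolerate hydroxide, hard carbon nucleophiles or long hydrogenation, and the phloroglucinol ring is easily over-substituted. The enabling feature is that C1' carries C2 of flavone 1, a carbon at the carboxylic acid oxidation level, directly beside C2', while C8 lies between two oxygens. C2, C1', C2', C8, C8a and the oxygen on C8a can therefore be tied into a six-membered lactone fused to rings B and D, made from a 2-halobenzoic acid and a triphenol whose three ring carbons are equivalent.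

## Retrosynthesis

**19 to 18.** The four phenols of 19 are traced back to the benzyl ethers of 18; only O–C bonds are cut. Benzyl is preferred to methyl because two methyl ethers must remain, and to acetal or silyl groups because the ethers must pass through amide base, sulfonic acid and Lewis-acidic magnesium conditions. The forward step asks for a hydrogenolysis that stops before the pyranone C2=C3 bonds react.

**18 to 12 and 13.** Ring E is opened at O1–C2 and C3–C4, giving salicylaldehyde 12 and alkyne 13. Alkyne 13 brings C2, C3 and ring F; the aldehyde carbon becomes C4. The neighbouring cut at C2–C3 (aroyl transfer to an ortho-hydroxyacetophenone) would need an acetyl group on ring D, for which no ortho-specific introduction compatible with benzyl ethers is at hand. The forward sequence runs through carbinol 15, ynone 16 and amino enone 17. It asks for an acetylide addition that spares the pyranone of flavone 1 and for a closure that is 6-endo, not 5-exo.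

**12 to 10.** The formyl carbon is removed from C4a, leaving phenol 10 (the hydroxymethyl stage 11 lies between them in the forward sense). This cut is preferred to an electrophilic acylation, which would have to choose between C4a and C6, both strongly activated. Phenol 10 has exactly one free hydroxyl and that hydroxyl has exactly one free ortho carbon, so a phenoxide-delivered formylation fixes the 8-linkage.

**10 to 9, then 5 and 7.** Ring C is opened at O1–C2 to diketone 9, and 9 is cut at C2–C3 into lactone 5 and ketone 7 (reacting as its dianion 8). The lactone carbonyl of 5 is C2 of flavone 1 and is an aryl ester, hence an activated acyl donor. Its leaving group is the ring D oxygen beside C8, so the step that builds the carbon chain of flavone 1 also uncovers the one hydroxyl needed for ring E. Hydrolysing the lactone and running a classical ester rearrangement would need a third kind of protecting group for that hydroxyl and several more steps.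

**7 to 6.** One benzyl group is removed from the symmetrical ring-A ketone 6. The mono-ether keeps flavone 1 free of a second phenoxide during formylation and acetylide addition, and it leaves in the final hydrogenolysis.

**5 to 4.** The two benzyl ethers of 5 are cut back to the diphenol 4. Benzylation while the lactone is closed is what distinguishes the third ring D oxygen from the other two.

**4 to 1 and 2.** The lactone C–O bond is opened to acid 3, and the biaryl bond C2'–C8 is cut to give 2-bromo-4-methoxybenzoic acid 1 and phloroglucinol 2. Both are purchased and used unprotected. This cut is preferred to a cross-coupling of two protected, tri-ortho-substituted partners because the equivalence of the three ring carbons of 2 removes any site question, and the carboxyl group of 1 both assists the arylation and closes the ring. The forward reaction must arylate carbon, not oxygen, and must stop after one arylation.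

## Roads not taken

**Alternative 1: aryne three-component coupling around ring B.**
- **Cut and key step.** Both bonds from ring B to its neighbours are cut, C2'–C8 and C1'–C2. The aryne precursor 3-chloro-2-iodo-5-methoxyphenyl 4-chlorobenzenesulfonate A2 would undergo iodine–magnesium exchange with i-PrMgCl and lose sulfonate. 2,4,6-Tris(methoxymethoxy)phenylmagnesium bromide A3 would add to the aryne at the carbon remote from chlorine, and the new arylmagnesium at C1' would be trapped with CO2 to give acid A1.
- **Merits.** Both bonds form in one flask without a transition metal, the hindered bond is made by addition, not coupling, and ring D arrives fully protected. In convergence this road is better than the chosen one, and it does not depend on a copper reaction of an unprotected triphenol.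
- **Weak points.** The chlorine that directs the addition is absent from the target and must be removed later. The carboxyl group of A1 sits between chlorine and a tris-alkoxyaryl ring, so acylating the ring-A ketone with it would be far harder than opening the planar lactone 5. All three ring D oxygens carry the same acetal, so after acylation of ring D the closure could use the oxygen beside C8 or the one para to it, and the 8- versus 6-linkage stays open. A2 and A3 each need several steps.
- **Comparison.** The chosen plan sets against the better convergence one step from two purchased compounds, no spectator halogen, and a lactone that both activates the carboxyl carbon and marks one oxygen.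

**Alternative 2: two-directional oxidative cyclisation of a bichalcone.**
- **Cut and key step.** O1–C2 is cut in both flavones, back to the bis(2'-hydroxychalcone) A5. Heating A5 with catalytic I2 in DMSO would close rings C and E by oxa-Michael addition and dehydrogenation and give the tri-O-benzyl ether A4, one hydrogenolysis from 19.
- **Merits.** Both heterocycles form in one operation with cheap reagents. The end of this route is clearly shorter than the chosen one, which spends two steps on ring C and three on ring E.
- **Weak points.** The key step does not touch the hardest bond. A5 already contains the tri-ortho-substituted C2'–C8 bond and exactly one free hydroxyl beside C8, so the biaryl coupling and the oxygen differentiation are only moved into the preparation of A5. The two different aldol condensations must be ordered, since a precursor with both an aryl aldehyde and an aryl methyl ketone would self-condense. In A5 the ring D hydroxyl can also add to the ring-B enone to form a six-membered ether, competing with closure of ring C.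
- **Comparison.** The chosen plan sets against the shorter endgame a first step that solves the biaryl bond and the oxygen choice together, and a flavone 1 built at the carboxyl oxidation level with no oxidation beside free electron-rich phenols.

**Alternative 3: Danheiser benzannulation that builds ring D on ring B.**
- **Cut and key step.** Three bonds of ring D are cut (C8–C8a, C6–C7, C4a–C8a). Heating 3-ethoxycyclobut-2-en-1-one A7 with the ring-B siloxyalkyne A8 would give phenol A6 through a vinylketene, [2+2] addition, ring opening and six-electron electrocyclisation.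
- **Merits.** No biaryl coupling is needed, because the hindered bond is already the aryl–alkyne bond. Ring D is born with three different oxygen substituents (free hydroxyl, silyl ether, ethyl ether), a finer differentiation than the chosen plan reaches, with regiochemistry fixed by mechanism.
- **Weak points.** A8 is not purchasable and needs several steps. The ethoxy group would later have to be cleaved beside two aryl methyl ethers, which no reagent does selectively, so A7 would have to be replaced by a benzyloxy analogue that must itself be made. Ring B of A6 carries bromine at C1', so C2 of flavone 1 must still be introduced next to the hindered axis without lactone activation. A ring that can be bought as 2 is rebuilt from small pieces.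
- **Comparison.** The chosen plan needs only "two oxygens alike, one different", which the lactone provides in one step from purchased materials with the carboxyl carbon already in place.

Key step: step 1

Assumption: the C2'–C8 axis has three ortho substituents and may rotate slowly, but the target is specified without axial configuration, so no control of the axis is planned.

## Route

Step 1
Reactants: 1 2-bromo-4-methoxybenzoic acid; 2 phloroglucinol (benzene-1,3,5-triol)
Product: 4 1,3-dihydroxy-9-methoxy-6H-benzo[c]chromen-6-one, via 4-methoxy-2-(2,4,6-trihydroxyphenyl)benzoic acid 3 (not isolated)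
Conditions: 2 (3 equiv), NaOH, degassed H2O, 100 °C; CuSO4 (10 mol%, aq), 100 °C; then aq HCl
Reagents that add atoms: none
Why: Hurtley reaction, the copper-mediated C-arylation of a 1,3-diphenol by a 2-bromobenzoic acid, which is established for resorcinol-type phenols and gives benzo[c]chromen-6-ones directly. CuSO4 is reduced in the phenoxide medium to monovalent copper, which the carboxylate of 1 binds and holds beside the C–Br bond; within this chelate bromide is replaced by a ring carbon of the phloroglucinol anion, reacting as the enolate of its keto tautomer, and tautomerisation restores the aromatic ring to give acid 3. The ring closes by 6-exo-trig acyl substitution of the phenol beside the new bond on the carboxyl group, driven on acidification by the insolubility of the planar lactone 4. No stereocentre is formed. Three selectivities are needed: carbon against oxygen arylation is secured by the soft, enolate-like carbon of the triphenol anion; the site on 2 needs no control because its three ring carbons are equivalent; single against multiple arylation is secured by the excess of 2 and by the lower electron density of the product ring once one oxygen is acylated. The methyl ether meta to bromine is a spectator.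

Step 2
Reactants: 4 1,3-dihydroxy-9-methoxy-6H-benzo[c]chromen-6-one
Product: 5 1,3-bis(benzyloxy)-9-methoxy-6H-benzo[c]chromen-6-one
Conditions: BnBr (2.5 equiv), K2CO3, DMF, 60 °C
Reagents that add atoms: benzyl bromide, BrCc1ccccc1
Why: Williamson ether synthesis; the two phenols are the only acidic sites, the polar aprotic solvent favours O- over C-alkylation of the resorcinol-type ring, and the aryl lactone is stable to carbonate in the absence of water.

Step 3
Reactants: 6 2',6'-dihydroxy-4'-methoxyacetophenone
Product: 7 1-[2-(benzyloxy)-6-hydroxy-4-methoxyphenyl]ethan-1-one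
Conditions: BnBr (1.0 equiv), K2CO3, acetone, reflux
Reagents that add atoms: benzyl bromide, BrCc1ccccc1
Why: Williamson ether synthesis on a symmetrical ketone: the two hydroxyls are equivalent, so only one mono-ether can form, and after the first alkylation the remaining hydroxyl is held in a hydrogen bond to the carbonyl, which slows the second.

Step 4
Reactants: 7 1-[2-(benzyloxy)-6-hydroxy-4-methoxyphenyl]ethan-1-one; 5 1,3-bis(benzyloxy)-9-methoxy-6H-benzo[c]chromen-6-one
Product: 9 1-[2-(benzyloxy)-6-hydroxy-4-methoxyphenyl]-3-{2-[2,4-bis(benzyloxy)-6-hydroxyphenyl]-4-methoxyphenyl}propane-1,3-dione, via dilithium 3-(benzyloxy)-5-methoxy-2-(1-oxidoethenyl)phenolate 8 (not isolated)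
Conditions: 7 (1.2 equiv), LiN(SiMe3)2 (3.6 equiv), THF, −78 °C; then 5, −78 °C → rt; aq NH4Cl
Reagents that add atoms: none
Why: Crossed Claisen acylation of a ketone enolate by an aryl ester, the intermolecular counterpart of the acyl transfer in the Baker–Venkataraman rearrangement; the leaving group is the ring D phenoxide, so C2–C3 of flavone 1 forms while the one oxygen beside C8 is uncovered. The third equivalent of base deprotonates the 1,3-diketone and makes the opening irreversible, and any acylation on the ring A phenoxide oxygen would give an aryl ester that the same base rearranges to 9.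

Step 5
Reactants: 9 1-[2-(benzyloxy)-6-hydroxy-4-methoxyphenyl]-3-{2-[2,4-bis(benzyloxy)-6-hydroxyphenyl]-4-methoxyphenyl}propane-1,3-dione
Product: 10 5-(benzyloxy)-2-{2-[2,4-bis(benzyloxy)-6-hydroxyphenyl]-4-methoxyphenyl}-7-methoxy-4H-chromen-4-one
Conditions: p-TsOH·H2O (20 mol%), toluene, 80 °C
Reagents that add atoms: none
Why: Acid-catalysed cyclodehydration of a 1-(2-hydroxyaryl)-1,3-diketone, the closing stage of the Baker–Venkataraman flavone synthesis: the ring A hydroxyl adds to the ring-B carbonyl (6-exo-trig) and water is lost. Closure by the ring D hydroxyl on the same carbon gives only a hemiketal or enol ether that reopens under acid, whereas the 4-pyranone does not, so the equilibrium should drain to 10; catalytic sulfonic acid in toluene spares the benzyl ethers.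

Step 6
Reactants: 10 5-(benzyloxy)-2-{2-[2,4-bis(benzyloxy)-6-hydroxyphenyl]-4-methoxyphenyl}-7-methoxy-4H-chromen-4-one
Product: 12 5-(benzyloxy)-2-{2-[4,6-bis(benzyloxy)-3-formyl-2-hydroxyphenyl]-4-methoxyphenyl}-7-methoxy-4H-chromen-4-one, via ortho-hydroxymethyl phenol 11 (not isolated)
Conditions: MgCl2, Et3N, (CH2O)n, MeCN, reflux; aq HCl
Reagents that add atoms: formaldehyde (from paraformaldehyde), C=O
Why: Magnesium-mediated ortho-formylation (Casnati–Skattebøl): the magnesium phenoxide of the only free hydroxyl binds formaldehyde and delivers it through a six-membered transition state to the single free ortho carbon, the future C4a, and the benzylic alkoxide of 11 passes a hydride to a second formaldehyde (Oppenauer-type). The carbon para to the hydroxyl (future C6) is out of reach of this delivery, and flavone 1, with its 5-benzyl ether, offers no second phenoxide.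

Step 7
Reactants: 13 1-(benzyloxy)-4-ethynylbenzene; 12 5-(benzyloxy)-2-{2-[4,6-bis(benzyloxy)-3-formyl-2-hydroxyphenyl]-4-methoxyphenyl}-7-methoxy-4H-chromen-4-one
Product: 15 5-(benzyloxy)-2-{2-[4,6-bis(benzyloxy)-3-{3-[4-(benzyloxy)phenyl]-1-hydroxyprop-2-yn-1-yl}-2-hydroxyphenyl]-4-methoxyphenyl}-7-methoxy-4H-chromen-4-one (racemic at the carbinol carbon), via lithium [4-(benzyloxy)phenyl]acetylide 14 (not isolated)
Conditions: 13 (3.0 equiv), n-BuLi (2.9 equiv), THF, −78 °C; then 12, −78 → −20 °C; aq NH4Cl
Reagents that add atoms: none
Why: 1,2-Addition of a lithium acetylide to an aldehyde, applied to a free salicylaldehyde with an extra equivalent for the phenol. At low temperature the aldehyde is far more electrophilic than the vinylogous-ester carbonyl of flavone 1, and the slight deficit of n-BuLi leaves no alkyllithium. The carbinol centre forms without control and is erased in step 8.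

Step 8
Reactants: 15 5-(benzyloxy)-2-{2-[4,6-bis(benzyloxy)-3-{3-[4-(benzyloxy)phenyl]-1-hydroxyprop-2-yn-1-yl}-2-hydroxyphenyl]-4-methoxyphenyl}-7-methoxy-4H-chromen-4-one
Product: 18 5,7-bis(benzyloxy)-2-[4-(benzyloxy)phenyl]-8-{2-[5-(benzyloxy)-7-methoxy-4-oxo-4H-chromen-2-yl]-5-methoxyphenyl}-4H-chromen-4-one, via ortho-hydroxyaryl ynone 16 (not isolated), via diethylamino enone 17 (not isolated)
Conditions: MnO2, CH2Cl2, rt; filter; then Et2NH, EtOH, 50 °C
Reagents that add atoms: none
Why: MnO2 oxidises the benzylic propargylic alcohol to ynone 16 and leaves the aryl ethers alone; diethylamine then adds to the ynone to give amino enone 17, and the phenol displaces the amine at the β-carbon by addition–elimination. That closure can only be six-membered (6-endo), so the aurone from 5-exo closure is avoided, and both geometric isomers of 17 converge on the pyranone of ring E.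

Step 9
Reactants: 18 5,7-bis(benzyloxy)-2-[4-(benzyloxy)phenyl]-8-{2-[5-(benzyloxy)-7-methoxy-4-oxo-4H-chromen-2-yl]-5-methoxyphenyl}-4H-chromen-4-one
Product: 19 5,7-dihydroxy-8-[2-(5-hydroxy-7-methoxy-4-oxo-4H-chromen-2-yl)-5-methoxyphenyl]-2-(4-hydroxyphenyl)-4H-chromen-4-one
Conditions: H2 (1 atm), Pd/C (10% Pd), THF–MeOH, rt
Reagents that add atoms: none
Why: Catalytic hydrogenolysis of four aryl benzyl ethers; aryl methyl ethers are inert and the pyranone C2=C3 bonds are reduced much more slowly, so the reaction is stopped once four equivalents of H2 are taken up.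

## Compound list

1 | 2-bromo-4-methoxybenzoic acid | COc1ccc(C(=O)O)c(Br)c1 | starting material
2 | phloroglucinol (benzene-1,3,5-triol) | Oc1cc(O)cc(O)c1 | starting material
3 | 4-methoxy-2-(2,4,6-trihydroxyphenyl)benzoic acid | COc1ccc(C(=O)O)c(-c2c(O)cc(O)cc2O)c1 | intermediate (not isolated)
4 | 1,3-dihydroxy-9-methoxy-6H-benzo[c]chromen-6-one | COc1ccc2c(c1)-c1c(O)cc(O)cc1OC2=O | intermediate
5 | 1,3-bis(benzyloxy)-9-methoxy-6H-benzo[c]chromen-6-one | COc1ccc2c(c1)-c1c(OCc3ccccc3)cc(OCc3ccccc3)cc1OC2=O | intermediate
6 | 2',6'-dihydroxy-4'-methoxyacetophenone | CC(=O)c1c(O)cc(OC)cc1O | starting material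
7 | 1-[2-(benzyloxy)-6-hydroxy-4-methoxyphenyl]ethan-1-one | CC(=O)c1c(O)cc(OC)cc1OCc1ccccc1 | intermediate
8 | dilithium 3-(benzyloxy)-5-methoxy-2-(1-oxidoethenyl)phenolate (dianion of 7) | [Li+].[Li+].C=C([O-])c1c([O-])cc(OC)cc1OCc1ccccc1 | intermediate (not isolated)
9 | 1-[2-(benzyloxy)-6-hydroxy-4-methoxyphenyl]-3-{2-[2,4-bis(benzyloxy)-6-hydroxyphenyl]-4-methoxyphenyl}propane-1,3-dione | COc1ccc(C(=O)CC(=O)c2c(O)cc(OC)cc2OCc2ccccc2)c(-c2c(O)cc(OCc3ccccc3)cc2OCc2ccccc2)c1 | intermediate
10 | 5-(benzyloxy)-2-{2-[2,4-bis(benzyloxy)-6-hydroxyphenyl]-4-methoxyphenyl}-7-methoxy-4H-chromen-4-one | COc1ccc(-c2cc(=O)c3c(OCc4ccccc4)cc(OC)cc3o2)c(-c2c(O)cc(OCc3ccccc3)cc2OCc2ccccc2)c1 | intermediate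
11 | 5-(benzyloxy)-2-{2-[4,6-bis(benzyloxy)-2-hydroxy-3-(hydroxymethyl)phenyl]-4-methoxyphenyl}-7-methoxy-4H-chromen-4-one | COc1ccc(-c2cc(=O)c3c(OCc4ccccc4)cc(OC)cc3o2)c(-c2c(O)c(CO)c(OCc3ccccc3)cc2OCc2ccccc2)c1 | intermediate (not isolated)
12 | 5-(benzyloxy)-2-{2-[4,6-bis(benzyloxy)-3-formyl-2-hydroxyphenyl]-4-methoxyphenyl}-7-methoxy-4H-chromen-4-one | COc1ccc(-c2cc(=O)c3c(OCc4ccccc4)cc(OC)cc3o2)c(-c2c(O)c(C=O)c(OCc3ccccc3)cc2OCc2ccccc2)c1 | intermediate
13 | 1-(benzyloxy)-4-ethynylbenzene | C#Cc1ccc(OCc2ccccc2)cc1 | starting material
14 | lithium [4-(benzyloxy)phenyl]acetylide | [Li+].[C-]#Cc1ccc(OCc2ccccc2)cc1 | intermediate (not isolated)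
15 | 5-(benzyloxy)-2-{2-[4,6-bis(benzyloxy)-3-{3-[4-(benzyloxy)phenyl]-1-hydroxyprop-2-yn-1-yl}-2-hydroxyphenyl]-4-methoxyphenyl}-7-methoxy-4H-chromen-4-one, racemic at the carbinol carbon | COc1ccc(-c2cc(=O)c3c(OCc4ccccc4)cc(OC)cc3o2)c(-c2c(O)c(C(O)C#Cc3ccc(OCc4ccccc4)cc3)c(OCc3ccccc3)cc2OCc2ccccc2)c1 | intermediate
16 | 5-(benzyloxy)-2-{2-[4,6-bis(benzyloxy)-3-{3-[4-(benzyloxy)phenyl]prop-2-ynoyl}-2-hydroxyphenyl]-4-methoxyphenyl}-7-methoxy-4H-chromen-4-one | COc1ccc(-c2cc(=O)c3c(OCc4ccccc4)cc(OC)cc3o2)c(-c2c(O)c(C(=O)C#Cc3ccc(OCc4ccccc4)cc3)c(OCc3ccccc3)cc2OCc2ccccc2)c1 | intermediate (not isolated)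
17 | 5-(benzyloxy)-2-{2-[4,6-bis(benzyloxy)-3-{(E)-3-[4-(benzyloxy)phenyl]-3-(diethylamino)prop-2-enoyl}-2-hydroxyphenyl]-4-methoxyphenyl}-7-methoxy-4H-chromen-4-one (drawn E; either isomer closes) | COc1ccc(-c2cc(=O)c3c(OCc4ccccc4)cc(OC)cc3o2)c(-c2c(O)c(C(=O)/C=C(/N(CC)CC)c3ccc(OCc4ccccc4)cc3)c(OCc3ccccc3)cc2OCc2ccccc2)c1 | intermediate (not isolated)
18 | 5,7-bis(benzyloxy)-2-[4-(benzyloxy)phenyl]-8-{2-[5-(benzyloxy)-7-methoxy-4-oxo-4H-chromen-2-yl]-5-methoxyphenyl}-4H-chromen-4-one | COc1ccc(-c2cc(=O)c3c(OCc4ccccc4)cc(OC)cc3o2)c(-c2c(OCc3ccccc3)cc(OCc3ccccc3)c3c(=O)cc(-c4ccc(OCc5ccccc5)cc4)oc23)c1 | intermediate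
19 | 5,7-dihydroxy-8-[2-(5-hydroxy-7-methoxy-4-oxo-4H-chromen-2-yl)-5-methoxyphenyl]-2-(4-hydroxyphenyl)-4H-chromen-4-one | COc1ccc(-c2cc(=O)c3c(O)cc(OC)cc3o2)c(-c2c(O)cc(O)c3c(=O)cc(-c4ccc(O)cc4)oc23)c1 | target

## Step count and risks

Total steps: 9. Longest linear sequence: 8 (steps 1, 2, 4, 5, 6, 7, 8, 9); step 3 is a one-step branch.

**Step 1 (key step).** The lactone product still has an activated ring and may be arylated a second time. The bromo acid may also be lost to hydroxy-debromination or protodebromination in hot alkali, and some arylation may occur on oxygen. Fallback, from 1 to 5: Steglich esterification of 1 with purchased 3,5-bis(benzyloxy)phenol (DCC, DMAP, CH2Cl2) should give 3,5-bis(benzyloxy)phenyl 2-bromo-4-methoxybenzoate F1. Intramolecular direct arylation (Pd(OAc)2, PPh3, K2CO3, DMA, 120 °C; oxidative addition of zerovalent palladium into C–Br, then C–H arylation at either of the two equivalent carbons ortho to the ester oxygen) should then close the same biaryl bond and give lactone 5 directly, rejoining the route at step 4.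

**Step 4.** Acyl transfer may stall: the polyanion of 7 may aggregate and react slowly with the lactone, or proton exchange with the forming diketone may consume enolate before the lactone is used up. Fallback, from 5 to 10 at a lower oxidation level: reduction of 5 with (i-Bu)2AlH at −78 °C should give 1,3-bis(benzyloxy)-9-methoxy-6H-benzo[c]chromen-6-ol F2, the ring tautomer of the hydroxy aldehyde. Claisen–Schmidt condensation of F2 with 7 (KOH, EtOH) should give (E)-1-[2-(benzyloxy)-6-hydroxy-4-methoxyphenyl]-3-{2-[2,4-bis(benzyloxy)-6-hydroxyphenyl]-4-methoxyphenyl}prop-2-en-1-one F3. Oxidative cyclisation of F3 (catalytic I2, DMSO, 120 °C) should give 10.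

**Step 5.** Closure may go through the ring D hydroxyl instead of the ring A hydroxyl, or the benzyl ether peri to the carbonyl may be lost under acid. Fallback, from 9 to 10: silylation of the unchelated ring D hydroxyl of 9 (t-BuMe2SiCl, imidazole, DMF) should give 1-[2-(benzyloxy)-6-hydroxy-4-methoxyphenyl]-3-{2-[2,4-bis(benzyloxy)-6-(tert-butyldimethylsilyloxy)phenyl]-4-methoxyphenyl}propane-1,3-dione F4. Cyclodehydration, now possible only through ring A, should give 5-(benzyloxy)-2-{2-[2,4-bis(benzyloxy)-6-(tert-butyldimethylsilyloxy)phenyl]-4-methoxyphenyl}-7-methoxy-4H-chromen-4-one F5, and Bu4NF should return 10.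

**Step 7.** Chemoselectivity may be poor: the acetylide may add to C4 or C2 of flavone 1, or addition to the phenoxide-deactivated, doubly ortho-substituted aldehyde may be too slow at a temperature where the pyranone is safe. Fallback, from 10 to 18 without a carbanion: iodination of 10 ortho to the free hydroxyl (N-iodosuccinimide, CH2Cl2, 0 °C) should give 5-(benzyloxy)-2-{2-[4,6-bis(benzyloxy)-2-hydroxy-3-iodophenyl]-4-methoxyphenyl}-7-methoxy-4H-chromen-4-one F6. Carbonylative Sonogashira coupling of F6 with 13 (PdCl2(PPh3)2, CO 1 atm, Et2NH) should pass through 16 and 17 in the flask and give 18. The ortho- versus para-selectivity of the iodination is not fixed by mechanism as it is in the formylation, which is why this remains the fallback.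

**Step 9.** The pyranone C2=C3 bonds may be over-reduced, or cleavage of the hindered 7''-ether may stall as partly deprotected material precipitates. Fallback, from 18 to 19: Lewis-acid debenzylation with BCl3 and pentamethylbenzene as cation scavenger (CH2Cl2, −78 °C), which involves no reduction; the unchelated methyl ethers should survive at this temperature.

## Further compounds

F1 | step 1 | 3,5-bis(benzyloxy)phenyl 2-bromo-4-methoxybenzoate | COc1ccc(C(=O)Oc2cc(OCc3ccccc3)cc(OCc3ccccc3)c2)c(Br)c1
F2 | step 4 | 1,3-bis(benzyloxy)-9-methoxy-6H-benzo[c]chromen-6-ol (racemic lactol) | COc1ccc2c(c1)-c1c(OCc3ccccc3)cc(OCc3ccccc3)cc1OC2O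
F3 | step 4 | (E)-1-[2-(benzyloxy)-6-hydroxy-4-methoxyphenyl]-3-{2-[2,4-bis(benzyloxy)-6-hydroxyphenyl]-4-methoxyphenyl}prop-2-en-1-one | COc1ccc(/C=C/C(=O)c2c(O)cc(OC)cc2OCc2ccccc2)c(-c2c(O)cc(OCc3ccccc3)cc2OCc2ccccc2)c1
F4 | step 5 | 1-[2-(benzyloxy)-6-hydroxy-4-methoxyphenyl]-3-{2-[2,4-bis(benzyloxy)-6-(tert-butyldimethylsilyloxy)phenyl]-4-methoxyphenyl}propane-1,3-dione | COc1ccc(C(=O)CC(=O)c2c(O)cc(OC)cc2OCc2ccccc2)c(-c2c(O[Si](C)(C)C(C)(C)C)cc(OCc3ccccc3)cc2OCc2ccccc2)c1
F5 | step 5 | 5-(benzyloxy)-2-{2-[2,4-bis(benzyloxy)-6-(tert-butyldimethylsilyloxy)phenyl]-4-methoxyphenyl}-7-methoxy-4H-chromen-4-one | COc1ccc(-c2cc(=O)c3c(OCc4ccccc4)cc(OC)cc3o2)c(-c2c(O[Si](C)(C)C(C)(C)C)cc(OCc3ccccc3)cc2OCc2ccccc2)c1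
F6 | step 7 | 5-(benzyloxy)-2-{2-[4,6-bis(benzyloxy)-2-hydroxy-3-iodophenyl]-4-methoxyphenyl}-7-methoxy-4H-chromen-4-one | COc1ccc(-c2cc(=O)c3c(OCc4ccccc4)cc(OC)cc3o2)c(-c2c(O)c(I)c(OCc3ccccc3)cc2OCc2ccccc2)c1
F0 | step 9 | none | none
A1 | alternative 1 | 2-chloro-4-methoxy-6-[2,4,6-tris(methoxymethoxy)phenyl]benzoic acid | COc1cc(Cl)c(C(=O)O)c(-c2c(OCOC)cc(OCOC)cc2OCOC)c1
A2 | alternative 1 | 3-chloro-2-iodo-5-methoxyphenyl 4-chlorobenzenesulfonate | COc1cc(Cl)c(I)c(OS(=O)(=O)c2ccc(Cl)cc2)c1
A3 | alternative 1 | 2,4,6-tris(methoxymethoxy)phenylmagnesium bromide | COCOc1cc(OCOC)c([Mg]Br)c(OCOC)c1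
A4 | alternative 2 | tri-O-benzyl ether of the target with free 5-hydroxyl on flavone 1 | COc1ccc(-c2cc(=O)c3c(O)cc(OC)cc3o2)c(-c2c(OCc3ccccc3)cc(OCc3ccccc3)c3c(=O)cc(-c4ccc(OCc5ccccc5)cc4)oc23)c1
A5 | alternative 2 | bis(2'-hydroxychalcone): (E)-3-{2-[4,6-bis(benzyloxy)-3-{(E)-3-[4-(benzyloxy)phenyl]prop-2-enoyl}-2-hydroxyphenyl]-4-methoxyphenyl}-1-(2,6-dihydroxy-4-methoxyphenyl)prop-2-en-1-one | COc1ccc(/C=C/C(=O)c2c(O)cc(OC)cc2O)c(-c2c(OCc3ccccc3)cc(OCc3ccccc3)c(C(=O)/C=C/c3ccc(OCc4ccccc4)cc3)c2O)c1
A6 | alternative 3 | 2-(2-bromo-5-methoxyphenyl)-5-ethoxy-3-(triisopropylsilyloxy)phenol | CCOc1cc(O)c(-c2cc(OC)ccc2Br)c(O[Si](C(C)C)(C(C)C)C(C)C)c1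
A7 | alternative 3 | 3-ethoxycyclobut-2-en-1-one | CCOC1=CC(=O)C1
A8 | alternative 3 | {[(2-bromo-5-methoxyphenyl)ethynyl]oxy}triisopropylsilane | COc1ccc(Br)c(C#CO[Si](C(C)C)(C(C)C)C(C)C)c1
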